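**Plan**

Numbering: C1 is the CH2OAc carbon. The ring is C2–C10: C2 bears C1, C3 bears the formyl carbon C18, C7 the methyl group, C9 the OH, and C10 the side chain that starts at C11.
Retrosynthesis: C3–C18 is cut first (enal ⇒ enol triflate ⇒ C3 ketone). The nine-membered ring is then traced back to a smaller ring by re-joining C3 to C7. After that C2–C3, C9–C10 and C7–C8 are cut.
Enabling feature: C3 and the methyl-bearing alkene carbon C7 are separated by three ring atoms (C4–C6) on one side and four (C8, C9, C10, C2) on the other. The nine-membered ring is therefore the perimeter of a bicyclo[4.3.0]nonane (cyclopentane C3–C7 fused to cyclohexane C7–C8–C9–C10–C2–C3), and O–C3–C7–C6–Sn is a γ-hydroxystannane set up for 1,4-fragmentation.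
Forward order: a cyclopentanone (C3–C7, tin on C6, allyl on C7) is made first. The chain C8–C9–C10–C2–C1 is attached by allylboration, and the cyclohexane is closed C2→C3 by addition of an epoxide-derived radical to the ketone. Cleavage of the C3–C7 bridge then enlarges the five-membered ring by four carbons to the nine-membered ring, and C18 enters by carbonylation.
Stereochemistry: C11 comes from (S)-citronellal, C9/C10 from a catalyst-controlled anti allylboration, and C2 from a chair-like radical cyclisation (trans to the C10 substituent). The 6E alkene comes from the antiperiplanar Sn/C3–C7 array fixed by trans alkylation of the stannyl enolate, and the C3=C4 geometry from ring-constrained enolisation.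
The cyclopentane stereocentres C3, C6 and C7 are helpers only and are all erased in the key step, so the stannyl ketone can be used as the racemate and both diastereomeric series converge.

Key step: step 9

Remark: 4–6 are racemic, so 8–12 (and F1–F4) are pairs of diastereomers that differ only in the sense of the cyclopentane centres C3/C6/C7; names and SMILES show the series from the drawn enantiomer of 5, the partner series has these centres inverted, and the oxirane carbon of 9 and 10 is left undefined because both epimers give the same radical.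

Step 1
Reactants: 1 (S)-citronellal
Product: 2 (E)-alkenylboronate 2-[(1E,4S)-4,8-dimethylnona-1,7-dien-1-yl]-4,4,5,5-tetramethyl-1,3,2-dioxaborolane
Conditions: CH2(Bpin)2, LiTMP, THF, 0 °C; then 1, −78 °C → rt
Reagents that add atoms: bis[(pinacolato)boryl]methane, C(B1OC(C)(C)C(C)(C)O1)B1OC(C)(C)C(C)(C)O1
Why: Boron–Wittig olefination, in which the lithiated geminal bis(boronate) adds to the aldehyde and eliminates a boron–oxygen unit to give the (E)-alkenylboronate (C1 introduced), while C11 is β to the carbonyl group and is not touched.

Step 2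
Reactants: 3 2-methylcyclopent-2-en-1-one
Product: 5 rac-(2S*,3S*)-2-allyl-2-methyl-3-(tributylstannyl)cyclopentan-1-one, via lithium enolate 4 (not isolated)
Conditions: Bu3SnH, LDA, THF, 0 °C; 3, −78 °C; allyl bromide, HMPA, −78 → −20 °C
Reagents that add atoms: tributyltin hydride, CCCC[SnH](CCCC)CCCC; allyl bromide, C=CCBr
Why: Tandem conjugate addition of Bu3SnLi and alkylation of the regiodefined enolate 4, in which allyl bromide approaches C7 anti to the bulky stannyl group on C6, so that allyl ends trans and methyl cis to tin, the relation that the key step later turns into the E-alkene.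

Step 3
Reactants: 5 rac-2-allyl-2-methyl-3-(tributylstannyl)cyclopentan-1-one
Product: 6 rac-2-[(1S*,5S*)-1-methyl-2-oxo-5-(tributylstannyl)cyclopentyl]acetaldehyde
Conditions: OsO4 (cat.), NaIO4, 2,6-lutidine, dioxane/H2O, rt
Reagents that add atoms: sodium periodate, [Na+].[O-]I(=O)(=O)=O (oxygen passed on through catalytic osmium tetroxide, O=[Os](=O)(=O)=O)
Why: Lemieux–Johnson cleavage of the only alkene gives the C9 aldehyde, the tetraalkylstannane and the ketone being inert to osmium tetroxide and periodate, and the buffered medium avoiding aldolisation.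

Step 4
Reactants: 2 (E)-alkenylboronate; 6 keto aldehyde
Product: 8 homoallylic alcohol 2-[(2S,3S,4S)-3-ethenyl-2-hydroxy-4,8-dimethylnon-7-en-1-yl]-2-methyl-3-(tributylstannyl)cyclopentan-1-one, via (E)-allylboronate 7 (not isolated)
Conditions: [Ir(cod)2]BF4 (cat.), PCy3 (cat., pre-activated with H2), (R)-TRIP (cat.), 4 Å MS, ClCH2CH2Cl, rt; aq. work-up
Reagents that add atoms: none
Why: Tandem alkene transposition and chiral-phosphoric-acid-catalysed allylboration, in which the iridium hydride moves the double bond of 2 by one position to the (E)-γ-substituted allylboronate 7, which adds to the aldehyde (not to the hindered ketone) through a closed Zimmerman–Traxler chair, so that the E-geometry gives the anti C9/C10 relation and (R)-TRIP directs Re-face attack (9S), the remote ring centres having no say.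

Step 5
Reactants: 8 homoallylic alcohol
Product: 9 epoxy alcohol (8 with the vinyl group C2=C1 converted into an oxirane)
Conditions: VO(acac)2 (cat.), t-BuOOH (decane), CH2Cl2, 0 °C → rt
Reagents that add atoms: tert-butyl hydroperoxide, CC(C)(C)OO
Why: Hydroxyl-directed vanadium-catalysed epoxidation of a homoallylic alcohol, in which only the vinyl group is within reach of the C9-bound vanadium peroxide, so that the remote trisubstituted alkene is spared, and the configuration of the new oxirane carbon does not matter because it becomes a planar radical in step 7.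

Step 6
Reactants: 9 epoxy alcohol
Product: 10 triethylsilyl ether of 9
Conditions: TESCl, imidazole, DMAP (cat.), CH2Cl2, 0 °C → rt
Reagents that add atoms: chlorotriethylsilane, CC[Si](Cl)(CC)CC
Why: Standard silylation that keeps the C9 oxygen from opening the epoxide, from quenching the radical of step 7, from binding lead in step 9 and from adding to C3 or to an acylpalladium later.

Step 7
Reactants: 10 silylated epoxy ketone
Product: 11 cis-hydrindane diol (7a-methyloctahydroinden-3a-ol with 1-SnBu3, 4-CH2OH, 5-[(2S)-6-methylhept-5-en-2-yl] and 6-OTES; 3a-OH, 7a-CH3 and 1-Sn all cis; 4-CH2OH trans and 6-OTES cis to the 5-side chain)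
Conditions: Cp2TiCl2 (20 mol %), Mn, 2,4,6-collidine·HCl, THF, rt, slow addition of 10
Reagents that add atoms: none
Why: Titanocene(III)-catalysed reductive epoxide opening gives the more substituted β-titanoxy radical at C2, which adds 6-exo to the C3 ketone (a known cyclisation mode of epoxy ketones) from the face that carries the tether (cis ring fusion) through a chair with the C10 side chain and the C1 oxymethyl group equatorial, which sets C2 trans to C10 from either epoxide epimer.

Step 8
Reactants: 11 cis-hydrindane diol
Product: 12 primary monoacetate of 11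
Conditions: Ac2O, pyridine, DMAP (cat.), CH2Cl2, 0 °C
Reagents that add atoms: acetic anhydride, CC(=O)OC(C)=O
Why: Chemoselective acylation, since the primary C1 hydroxyl reacts far faster than the hindered tertiary carbinol, which puts the acetate of the target in place and leaves only the C3 hydroxyl free for lead(IV).

Step 9
Reactants: 12 γ-hydroxystannane monoacetate
Product: 13 (4E,7S,8R,9S)-9-(acetoxymethyl)-5-methyl-8-[(2S)-6-methylhept-5-en-2-yl]-7-(triethylsilyloxy)cyclonon-4-en-1-one
Conditions: Pb(OAc)4 (1.2 equiv), benzene, rt → 50 °C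
Reagents that add atoms: none
Why: The tertiary C3–OH exchanges an acetate on Pb(IV); two-electron collapse of the lead alkoxide turns C3–O into the ketone and breaks the C3–C7 bond, while the antiperiplanar C6–Sn σ bond feeds the electron demand at C7 and tin leaves as Bu3SnOAc, so C6=C7 forms in the same event. The closest known reaction type is the oxidative Grob-type 1,4-fragmentation of γ-hydroxystannanes with lead tetraacetate or iodine(III), which is stereospecific and has been used to enlarge stannylated bicyclic carbinols and hemiketals to medium rings. The nine-membered ring is not closed end to end: it is the perimeter of the bicyclo[4.3.0]nonane and appears when the zero-atom bridge C3–C7 is cut, that is, the cyclopentane C3–C7 is expanded by the four carbons C8, C9, C10 and C2. No stereocentre is created; the one new stereo-element, the alkene, is fixed by the substrate, because tin is cis to the angular methyl group and pseudo-equatorial, hence anti to C3–C7, which places C5 and the methyl group on the same side (6E). C3, C6 and C7 all become trigonal, so both diastereomers of 12 should funnel into the single ketone 13, and the planar-chiral conformers first released should equilibrate by rotation of the E-alkene through the ring at the reaction temperature. The step needs cleavage of C3–C7 in preference to C3–C2 and C3–C4 and no attack on the two alkenes or on C2: only C7 enjoys β-tin stabilisation, the primary hydroxyl is masked as the acetate, and the neutral medium leaves the α-stereocentre C2, the β-acetate and the silyl ether alone.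

Step 10
Reactants: 13 cyclononenone
Product: 15 (1E,4E,7S,8R,9S)-9-(acetoxymethyl)-5-methyl-8-[(2S)-6-methylhept-5-en-2-yl]-7-(triethylsilyloxy)cyclonona-1,4-dien-1-yl trifluoromethanesulfonate, via potassium enolate 14 (not isolated)
Conditions: KHMDS (1.2 equiv), THF, −78 °C; Comins' reagent, −78 °C
Reagents that add atoms: Comins' reagent, N-(5-chloropyridin-2-yl)bis(trifluoromethanesulfonimide), FC(F)(F)S(=O)(=O)N(c1ccc(Cl)cn1)S(=O)(=O)C(F)(F)F
Why: Kinetic deprotonation at the unhindered C4 methylene (not at the tertiary C2–H, whose enolate would expel acetate) followed by O-sulfonylation, a ring that already holds an E-alkene being able to accommodate only a ring-cis C3=C4, so that C2 and C5 are cis in 14 as the target requires.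

Step 11
Reactants: 15 enol triflate
Product: 16 O-triethylsilyl hydroxyacetyldictyolal
Conditions: Pd(PPh3)4 (cat.), LiCl, CO (1–3 atm), Bu3SnH (syringe pump), THF, 50 °C
Reagents that add atoms: carbon monoxide, [C-]#[O+]
Why: Palladium-catalysed formylation of a vinyl triflate (Stille-type carbonylative reduction) by oxidative addition, CO insertion and hydride transfer with retention of the alkene geometry, slow addition of the hydride suppressing direct reduction and the merely homoallylic acetate offering no π-allyl pathway.

Step 12
Reactants: 16 O-triethylsilyl hydroxyacetyldictyolal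
Product: 17 hydroxyacetyldictyolal
Conditions: HF·pyridine, pyridine, THF, 0 °C
Reagents that add atoms: none
Why: Fluoride-driven cleavage of the triethylsilyl ether under buffered, weakly acidic conditions that leave the acetate, the enal and the skipped diene untouched and do not affect any stereocentre.

**Compound list**

1 | (S)-citronellal, (3S)-3,7-dimethyloct-6-enal | O=CC[C@@H](C)CCC=C(C)C | starting material
2 | 2-[(1E,4S)-4,8-dimethylnona-1,7-dien-1-yl]-4,4,5,5-tetramethyl-1,3,2-dioxaborolane | CC1(C)OB(/C=C/C[C@@H](C)CCC=C(C)C)OC1(C)C | intermediate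
3 | 2-methylcyclopent-2-en-1-one | CC1=CCCC1=O | starting material
4 | lithium 2-methyl-3-(tributylstannyl)cyclopent-1-en-1-olate (racemic, one enantiomer drawn, not isolated) | [Li]OC1=C(C)[C@@H]([Sn](CCCC)(CCCC)CCCC)CC1 | intermediate
5 | rac-(2S*,3S*)-2-allyl-2-methyl-3-(tributylstannyl)cyclopentan-1-one (allyl trans, methyl cis to tin; one enantiomer drawn) | O=C1CC[C@H]([Sn](CCCC)(CCCC)CCCC)[C@@]1(C)CC=C | intermediate
6 | rac-2-[(1S*,5S*)-1-methyl-2-oxo-5-(tributylstannyl)cyclopentyl]acetaldehyde (one enantiomer drawn) | O=C1CC[C@H]([Sn](CCCC)(CCCC)CCCC)[C@@]1(C)CC=O | intermediate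
7 | 2-[(2E,4S)-4,8-dimethylnona-2,7-dien-1-yl]-4,4,5,5-tetramethyl-1,3,2-dioxaborolane (not isolated) | CC1(C)OB(C/C=C/[C@@H](C)CCC=C(C)C)OC1(C)C | intermediate
8 | homoallylic alcohol, C9–OH and C10 side chain anti (partner diastereomer: O=C1CC[C@@H]([Sn](CCCC)(CCCC)CCCC)[C@]1(C)C[C@H](O)[C@@H](C=C)[C@@H](C)CCC=C(C)C) | O=C1CC[C@H]([Sn](CCCC)(CCCC)CCCC)[C@@]1(C)C[C@H](O)[C@@H](C=C)[C@@H](C)CCC=C(C)C | intermediate
9 | epoxy alcohol, oxirane carbon undefined (partner diastereomer: O=C1CC[C@@H]([Sn](CCCC)(CCCC)CCCC)[C@]1(C)C[C@H](O)[C@@H](C2CO2)[C@@H](C)CCC=C(C)C) | O=C1CC[C@H]([Sn](CCCC)(CCCC)CCCC)[C@@]1(C)C[C@H](O)[C@@H](C2CO2)[C@@H](C)CCC=C(C)C | intermediate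
10 | triethylsilyl ether of 9 (partner diastereomer: O=C1CC[C@@H]([Sn](CCCC)(CCCC)CCCC)[C@]1(C)C[C@H](O[Si](CC)(CC)CC)[C@@H](C2CO2)[C@@H](C)CCC=C(C)C) | O=C1CC[C@H]([Sn](CCCC)(CCCC)CCCC)[C@@]1(C)C[C@H](O[Si](CC)(CC)CC)[C@@H](C2CO2)[C@@H](C)CCC=C(C)C | intermediate
11 | cis-hydrindane diol, OH/CH3/Sn all cis, CH2OH trans to the side chain (partner diastereomer: O[C@@]12CC[C@@H]([Sn](CCCC)(CCCC)CCCC)[C@]1(C)C[C@H](O[Si](CC)(CC)CC)[C@H]([C@@H](C)CCC=C(C)C)[C@H]2CO) | O[C@]12CC[C@H]([Sn](CCCC)(CCCC)CCCC)[C@@]1(C)C[C@H](O[Si](CC)(CC)CC)[C@H]([C@@H](C)CCC=C(C)C)[C@H]2CO | intermediate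
12 | primary monoacetate of 11 (partner diastereomer: O[C@@]12CC[C@@H]([Sn](CCCC)(CCCC)CCCC)[C@]1(C)C[C@H](O[Si](CC)(CC)CC)[C@H]([C@@H](C)CCC=C(C)C)[C@H]2COC(C)=O) | O[C@]12CC[C@H]([Sn](CCCC)(CCCC)CCCC)[C@@]1(C)C[C@H](O[Si](CC)(CC)CC)[C@H]([C@@H](C)CCC=C(C)C)[C@H]2COC(C)=O | intermediate
13 | (4E,7S,8R,9S)-9-(acetoxymethyl)-5-methyl-8-[(2S)-6-methylhept-5-en-2-yl]-7-(triethylsilyloxy)cyclonon-4-en-1-one | CC(=O)OC[C@H]1C(=O)CC/C=C(\C)C[C@H](O[Si](CC)(CC)CC)[C@@H]1[C@@H](C)CCC=C(C)C | intermediate
14 | potassium C3,C4-enolate of 13, C2 and C5 cis (not isolated) | CC(=O)OC[C@H]1/C([O-])=C\C/C=C(\C)C[C@H](O[Si](CC)(CC)CC)[C@@H]1[C@@H](C)CCC=C(C)C.[K+] | intermediate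
15 | enol triflate of 13, C2 and C5 cis on C3=C4 | CC(=O)OC[C@H]1/C(OS(=O)(=O)C(F)(F)F)=C\C/C=C(\C)C[C@H](O[Si](CC)(CC)CC)[C@@H]1[C@@H](C)CCC=C(C)C | intermediate
16 | O-triethylsilyl hydroxyacetyldictyolal | CC(=O)OC[C@H]1/C(C=O)=C\C/C=C(\C)C[C@H](O[Si](CC)(CC)CC)[C@@H]1[C@@H](C)CCC=C(C)C | intermediate
17 | hydroxyacetyldictyolal, [(1R,2E,5E,8S,9R)-2-formyl-8-hydroxy-6-methyl-9-[(2S)-6-methylhept-5-en-2-yl]cyclonona-2,5-dien-1-yl]methyl acetate | CC(=O)OC[C@H]1/C(C=O)=C\C/C=C(\C)C[C@H](O)[C@@H]1[C@@H](C)CCC=C(C)C | target

Total step count: 12. Longest linear sequence: 11 steps (3 → 17, steps 2–12). The branch from 1 joins after one step.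

**Steps most likely to fail**

1. Step 7. The C2 radical may be lost before it reaches the ketone.
- It can be captured by a second titanium(III) and then suffer β-elimination (deoxygenation).
- It can undergo 1,5-hydrogen transfer from the allylic side-chain position.
- It can add 6-exo to the side-chain alkene.
- The 1,3-diaxial contact between the C9 silyl ether and the axial substituent on C7 slows the closure further.

The fallback replaces the radical closure by a polar one. It sets out from 10 and comes back at 11. The terminal epoxide is isomerised by a Meinwald rearrangement (Cr(TPP)OTf cat., ClCH2CH2Cl) to the C1 aldehyde F1. Pyrrolidine/AcOH (enamine catalysis) then closes C2–C3 by a 6-enolexo aldol addition to the ketone and gives the cis-hydrindane hydroxy aldehyde F2, in which C2 can settle in the equatorial, trans arrangement. NaBH4 in MeOH reduces the aldehyde to 11.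

2. Step 4. The iridium hydride may move the double bond further toward C11, with loss of that stereocentre, faster than the hindered γ-branched allylboronate is captured. Facial control by the acid may also be eroded by this bulk.

The fallback changes the C9–C10 bond formation to enamine catalysis. It sets out from 1 and 6 and comes back at 8, so step 1 is then not needed. An L-proline-catalysed cross-aldol reaction is used, with 1 added slowly as the donor and the neopentyl-type aldehyde 6 as the reluctant enamine former and acceptor. It gives the anti β-hydroxy aldehyde F3. Wittig methylenation (Ph3P=CH2, THF, −78 °C) of the aldehyde, which reacts before the hindered ketone, gives 8.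

3. Step 10. Proton exchange between enolate and ketone may move the enolate to C2, followed by loss of acetate (E1cB). Alternatively the enolate may attack the neighbouring ester.

The fallback changes the order of events so that no β-acyloxy ketone is ever enolised. It sets out from 11 and comes back at 15.
- The primary hydroxyl is silylated (TESCl, imidazole) to the bis(silyl ether) F4.
- Pb(OAc)4 fragments it as in step 9 to the cyclononenone F5.
- KHMDS and Comins' reagent give the enol triflate F6.
- PPTS in MeOH/CH2Cl2 at 0 °C removes the primary silyl group in preference to the hindered secondary one and gives the primary alcohol F7.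
- Ac2O/pyridine converts F7 into 15.

**Further compounds**

F1 | step 7 | C1 aldehyde from rearrangement of 10 (C2 is a methylene group) | O=C1CC[C@H]([Sn](CCCC)(CCCC)CCCC)[C@@]1(C)C[C@H](O[Si](CC)(CC)CC)[C@@H](CC=O)[C@@H](C)CCC=C(C)C
F2 | step 7 | cis-hydrindane hydroxy aldehyde (11 with CHO in place of CH2OH) | O[C@]12CC[C@H]([Sn](CCCC)(CCCC)CCCC)[C@@]1(C)C[C@H](O[Si](CC)(CC)CC)[C@H]([C@@H](C)CCC=C(C)C)[C@H]2C=O
F3 | step 4 | anti β-hydroxy aldehyde (8 with CHO in place of vinyl) | O=C1CC[C@H]([Sn](CCCC)(CCCC)CCCC)[C@@]1(C)C[C@H](O)[C@@H](C=O)[C@@H](C)CCC=C(C)C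
F4 | step 10 | bis(triethylsilyl ether) of the hydrindane triol, tertiary OH free | O[C@]12CC[C@H]([Sn](CCCC)(CCCC)CCCC)[C@@]1(C)C[C@H](O[Si](CC)(CC)CC)[C@H]([C@@H](C)CCC=C(C)C)[C@H]2CO[Si](CC)(CC)CC
F5 | step 10 | cyclononenone with C1–OTES (13 with TES in place of acetyl) | CC[Si](CC)(CC)OC[C@H]1C(=O)CC/C=C(\C)C[C@H](O[Si](CC)(CC)CC)[C@@H]1[C@@H](C)CCC=C(C)C
F6 | step 10 | enol triflate with C1–OTES | CC[Si](CC)(CC)OC[C@H]1/C(OS(=O)(=O)C(F)(F)F)=C\C/C=C(\C)C[C@H](O[Si](CC)(CC)CC)[C@@H]1[C@@H](C)CCC=C(C)C
F7 | step 10 | enol triflate with free C1–OH | OC[C@H]1/C(OS(=O)(=O)C(F)(F)F)=C\C/C=C(\C)C[C@H](O[Si](CC)(CC)CC)[C@@H]1[C@@H](C)CCC=C(C)C
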